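The readings come from a simulation for substances that don't exist; the scatter is artificial.

In a one-step world I would count turnovers of a single rate. These flasks had two products, so I counted the ratio of two rates.

| setting | Wednesday's | Sunday's | Friday's | alpha | zeta | eta |
|---|---|---|---|---|---|---|
| substrate | 0.050 M | 0.050 M | 0.050 M | 0.050 M (fed, over 25 min) | 0.050 M | 0.050 M |
| partner | 0.025 M | 0.035 M | 0.055 M | 0.0250 M | 0.0250 M | 0.0250 M (fed, over 25 min) |
| protic impurity | 1 mM | 1 mM | 1 mM | 1.00 mM | 1.00 mM | 1.00 mM |
| remark | run made earlier | run made earlier | run made earlier | all else is in the flask from the start; the feed brings no volume worth counting | everything together at the start | all else is in the flask from the start; the feed brings no volume worth counting |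
| time |  |  |  | 30 min | 30 min | 30 min |

| run | time / min | target / % | side product / % |
|---|---|---|---|
| Wednesday's | 1.33 | 0.9 | 2.0 |
| Wednesday's | 2.50 | 2.4 | 4.9 |
| Wednesday's | 4.00 | 5.1 | 8.2 |
| Wednesday's | 6.00 | 8.8 | 12.3 |
| Wednesday's | 10.0 | 12.8 | 18.7 |
| Wednesday's | 20.0 | 21.1 | 28.1 |
| Sunday's | 1.50 | 1.9 | 2.2 |
| Sunday's | 5.00 | 9.2 | 10.5 |
| Sunday's | 8.00 | 14.3 | 14.8 |
| Sunday's | 12.0 | 20.5 | 19.9 |
| Sunday's | 20.0 | 28.3 | 26.2 |
| Sunday's | 25.0 | 31.5 | 28.5 |
| Friday's | 2.00 | 4.2 | 3.3 |
| Friday's | 3.00 | 7.7 | 6.0 |
| Friday's | 5.00 | 14.2 | 9.6 |
| Friday's | 8.00 | 22.1 | 13.7 |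
| Friday's | 15.0 | 34.9 | 20.1 |
| Friday's | 25.0 | 45.5 | 23.5 |

(scatter of a reading: 0.3 percentage points)

- a species is counted by the substrate in it: one side product counts as two
- reactions considered so far: substrate <-> reactive form; partner + reactive form -> target; substrate + reactive form -> side product; partner + protic impurity -> quenched reagent

- the best flask by share of target in target plus side product; "all alike" if 1.5 percentage points covers them all (alpha / zeta / eta / all alike)
- share of target in target plus side product at the end, alpha
- share of target in target plus side product at the end, zeta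
- share of target in target plus side product at the end, eta

On Wednesday target formed at 0.914 mM min⁻¹ between 2.50 min and 6.00 min, and side product at 1.06 mM min⁻¹, counted in substrate. Between 10.0 min and 20.0 min these had slowed by factors of 2.20 and 2.25. Slowing so alike cancels in a ratio.

So I kept G = 1.56, a selectivity factor: target over side product at the last reading, divided by partner net of impurity per substrate. Friday's last reading gave 1.79, so G is rough.

I took target rate as following substrate and partner, and side-product rate as following substrate squared. If substrate climbed in a straight line through a steady feed, unconsumed, these rates would average half and a third of their full-charge values. A partner feed, reckoned the same way, halves the target rate and leaves the other.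

ratio = G · (c(partner) − c(protic impurity)) / c(substrate)

zeta: 0.751, share 42.9%

alpha: × 1.50 = 1.13, share 53.0%

eta: × 0.500 = 0.375, share 27.3%

That made alpha best in my reckoning. The forecast, which is not this reckoning, also named alpha: 51% (46% to 57%) for alpha, 43.5% (42% to 45.5%) for zeta, 28% (22% to 33%) for eta. Its ground for eta was “feeding partner starves target early”.

The flasks gave alpha as best: alpha 48.9%, zeta 42.5%, eta 28.4%.

    substrate ⇌ reactive form (K = 0.780, k = 0.00620 s⁻¹)
    partner + reactive form → target (k = 0.0340 L mol⁻¹ s⁻¹)
    substrate + reactive form → side product (k = 0.0200 L mol⁻¹ s⁻¹)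
    partner + protic impurity → quenched reagent (k = 0.680 L mol⁻¹ s⁻¹)

At the end of its feed, 25.0 min, alpha held target 15.5% and side product 14.5%, a ratio of 1.07 against my 1.13. Alpha had not come to rest at 30.0 min, with substrate at 34.2% and reactive form at 25.5%. At 300 min it held target 43.6% and side product 50.5%. Alpha's share there was 46.3% and eta's 41.0%, a gap of 5.3 percentage points, smaller than the 20 points at 30.0 min.

For alpha's neighbour with 0.020 M of substrate, G gave a ratio of 2.82, a share of 73.8%. The computed flask gave 72.1%.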